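**Retrosynthetic overview**
- Target ⇒ its 7,8-di-O-benzyl ether; the last step is a reductive debenzylation that spares the triene.
- (S)-Chroman ⇒ racemic chroman (enantioselective chromatography) ⇒ racemic chroman-4-one (C-4 deoxygenation).
- Key disconnection C3–C2, then O1–C2: intermolecular aldol condensation of a 2-hydroxyacetophenone with (E,E)-farnesylacetone, closed in the same pot by oxa-Michael addition (Kabbe). The dihydropyran is the only ring made; the benzene ring is bought.
- Acetophenone ⇒ 3,4,5-trimethoxytoluene (Friedel–Crafts acetylation, demethylation, 3,4-di-O-benzylation). Farnesylacetone ⇒ (E,E)-farnesol (bromide, acetoacetate alkylation, decarboxylation), so both E-alkenes are bought.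

Assumption: C-2 of the target is (S) by CIP (O > C-3 > C-1′ > CH3), i.e. opposite to natural (R)-tocotrienols; simple reagents (PBr3, AcCl, BnBr) are given on the reagent lines and are not numbered.

**Step 1**
Reactants: 1 (2E,6E)-farnesol
Product: 2 (2E,6E)-farnesyl bromide
Conditions: PBr3 (0.4 equiv), Et2O, −10 to 0 °C, 30 min; used crude
Reagents that add atoms: phosphorus tribromide BrP(Br)Br
Why: PBr3 bromination of a primary allylic alcohol (SN2 on the phosphite ester) is fast at −10 °C and keeps the 2E,6E geometry; no stereocentre is involved.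

**Step 2**
Reactants: 2 (2E,6E)-farnesyl bromide; 3 ethyl acetoacetate
Product: 4 ethyl (4E,8E)-2-acetyl-5,9,13-trimethyltetradeca-4,8,12-trienoate (racemic)
Conditions: NaH (1.4 equiv), 3 (1.5 equiv), THF, 0 °C → rt, 12 h
Reagents that add atoms: none
Why: Acetoacetic ester alkylation: the soft sodium enolate of 3 C-alkylates the primary allylic bromide by SN2 (excess enolate suppresses dialkylation); the new α-stereocentre is racemic and is erased in step 3.

**Step 3**
Reactants: 4 ethyl (4E,8E)-2-acetyl-5,9,13-trimethyltetradeca-4,8,12-trienoate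
Product: 6 (5E,9E)-6,10,14-trimethylpentadeca-5,9,13-trien-2-one, via β-keto acid 5 (not isolated)
Conditions: 5% aq NaOH, EtOH, rt, 12 h; then 2 M HCl to pH 2, 50 °C, 1 h
Reagents that add atoms: none
Why: Saponification followed by decarboxylation of the β-keto acid through its cyclic six-membered transition state (ketonic cleavage of the acetoacetic ester synthesis) gives the methyl ketone without touching the isolated E-alkenes.

**Step 4**
Reactants: 7 3,4,5-trimethoxytoluene
Product: 8 1-(2,3,4-trimethoxy-6-methylphenyl)ethan-1-one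
Conditions: AcCl (1.2 equiv), AlCl3 (1.2 equiv), CH2Cl2, 0 °C, 1 h
Reagents that add atoms: acetyl chloride CC(Cl)=O
Why: Friedel–Crafts acylation of a very electron-rich arene whose only two free positions are equivalent, so a single regioisomer forms (any 2-O-demethylated co-product converges in step 5).

**Step 5**
Reactants: 8 1-(2,3,4-trimethoxy-6-methylphenyl)ethan-1-one
Product: 9 1-(2,3,4-trihydroxy-6-methylphenyl)ethan-1-one
Conditions: BBr3 (4 equiv), CH2Cl2, −78 °C → rt, 12 h; H2O quench
Reagents that add atoms: none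
Why: BBr3 Lewis-acid cleavage of aryl methyl ethers frees all three phenols before any acid-sensitive polyene is present.

**Step 6**
Reactants: 9 1-(2,3,4-trihydroxy-6-methylphenyl)ethan-1-one
Product: 10 1-[3,4-bis(benzyloxy)-2-hydroxy-6-methylphenyl]ethan-1-one
Conditions: BnBr (2.05 equiv), K2CO3 (2.2 equiv), DMF, rt, Ar
Reagents that add atoms: benzyl bromide BrCc1ccccc1
Why: Williamson etherification in which the 2-OH, hydrogen-bonded to the ketone, is the least acidic and least nucleophilic phenol, so two equivalents of benzyl bromide alkylate only O-3 and O-4.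

**Step 7**
Reactants: 10 1-[3,4-bis(benzyloxy)-2-hydroxy-6-methylphenyl]ethan-1-one; 6 (5E,9E)-6,10,14-trimethylpentadeca-5,9,13-trien-2-one
Product: 12 racemic 7,8-bis(benzyloxy)-2,5-dimethyl-2-[(3E,7E)-4,8,12-trimethyltrideca-3,7,11-trien-1-yl]chroman-4-one, via enone 11 (not isolated)
Conditions: pyrrolidine (1.5 equiv), toluene, 4 Å MS, rt 12 h then reflux 6 h
Reagents that add atoms: none
Why: Kabbe chromanone synthesis: pyrrolidine (enamine/iminium) mediates the intermolecular aldol condensation between the acetyl CH3 of 10 and the ketone of 6 to give enone 11, whose phenol closes by intramolecular oxa-Michael addition; C-2 is created here without control, as the racemate that is resolved in step 9.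

**Step 8**
Reactants: 12 racemic chroman-4-one
Product: 14 racemic 7,8-bis(benzyloxy)-2,5-dimethyl-2-[(3E,7E)-4,8,12-trimethyltrideca-3,7,11-trien-1-yl]chromane, via chroman-4-ol 13 (not isolated)
Conditions: LiAlH4 (3 equiv)/AlCl3 (3 equiv), Et2O, 0 °C → reflux, 2 h; Rochelle salt work-up
Reagents that add atoms: none
Why: Mixed-hydride (chloroalane) hydrogenolysis: hydride reduction to the aluminium alkoxide, ionisation to the benzylic cation stabilised by O-1 and the 7-benzyloxy group, and a second hydride transfer give the CH2, while isolated alkenes, benzyl ethers and C-2 are untouched.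

**Step 9**
Reactants: 14 racemic chroman dibenzyl ether
Product: 15 (2S)-7,8-bis(benzyloxy)-2,5-dimethyl-2-[(3E,7E)-4,8,12-trimethyltrideca-3,7,11-trien-1-yl]chromane
Conditions: preparative chiral HPLC, cellulose tris(3,5-dimethylphenylcarbamate) phase, hexane/i-PrOH 99:1, 25 °C; (S)-antipode collected
Reagents that add atoms: none
Why: Resolution by preparative enantioselective chromatography: no bond is formed, the racemic C-2 centre from step 7 is separated into its antipodes (polysaccharide phases resolve 2R/2S tocotrienol-type chromans) and the (S)-enantiomer is identified by ECD (chroman helicity rule).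

**Step 10**
Reactants: 15 (2S)-chroman dibenzyl ether
Product: 16 (2S)-2,5-dimethyl-2-[(3E,7E)-4,8,12-trimethyltrideca-3,7,11-trien-1-yl]chromane-7,8-diol (target)
Conditions: preformed lithium naphthalenide (0.5 M in THF, 6 equiv), THF, −25 °C, 1 h; degassed aq NH4Cl, work-up under Ar
Reagents that add atoms: none
Why: Single-electron-transfer reductive cleavage of benzyl aryl ethers (Birch-type debenzylation) releases the catecholate and toluene, while non-conjugated trisubstituted alkenes, the chroman ether and the C-2 stereocentre are inert.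

**Compound list**
1 | (2E,6E)-3,7,11-trimethyldodeca-2,6,10-trien-1-ol [(E,E)-farnesol] | CC(C)=CCC/C(C)=C/CC/C(C)=C/CO | starting material
2 | (2E,6E)-1-bromo-3,7,11-trimethyldodeca-2,6,10-triene [(E,E)-farnesyl bromide] | CC(C)=CCC/C(C)=C/CC/C(C)=C/CBr | intermediate
3 | ethyl 3-oxobutanoate (ethyl acetoacetate) | CCOC(=O)CC(C)=O | starting material
4 | ethyl (4E,8E)-2-acetyl-5,9,13-trimethyltetradeca-4,8,12-trienoate (racemic) | CC(C)=CCC/C(C)=C/CC/C(C)=C/CC(C(C)=O)C(=O)OCC | intermediate
5 | (4E,8E)-2-acetyl-5,9,13-trimethyltetradeca-4,8,12-trienoic acid (racemic, not isolated) | CC(C)=CCC/C(C)=C/CC/C(C)=C/CC(C(C)=O)C(O)=O | intermediate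
6 | (5E,9E)-6,10,14-trimethylpentadeca-5,9,13-trien-2-one [(E,E)-farnesylacetone] | CC(C)=CCC/C(C)=C/CC/C(C)=C/CCC(C)=O | intermediate
7 | 3,4,5-trimethoxytoluene | COc1cc(C)cc(OC)c1OC | starting material
8 | 1-(2,3,4-trimethoxy-6-methylphenyl)ethan-1-one | CC(=O)c1c(C)cc(OC)c(OC)c1OC | intermediate
9 | 1-(2,3,4-trihydroxy-6-methylphenyl)ethan-1-one | CC(=O)c1c(C)cc(O)c(O)c1O | intermediate
10 | 1-[3,4-bis(benzyloxy)-2-hydroxy-6-methylphenyl]ethan-1-one | CC(=O)c1c(C)cc(OCc2ccccc2)c(OCc2ccccc2)c1O | intermediate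
11 | (6E,10E)-1-[3,4-bis(benzyloxy)-2-hydroxy-6-methylphenyl]-3,7,11,15-tetramethylhexadeca-2,6,10,14-tetraen-1-one (2E/2Z mixture, not isolated) | CC(C)=CCC/C(C)=C/CC/C(C)=C/CCC(C)=CC(=O)c1c(C)cc(OCc2ccccc2)c(OCc2ccccc2)c1O | intermediate
12 | racemic 7,8-bis(benzyloxy)-2,5-dimethyl-2-[(3E,7E)-4,8,12-trimethyltrideca-3,7,11-trien-1-yl]chroman-4-one | CC(C)=CCC/C(C)=C/CC/C(C)=C/CCC1(C)CC(=O)c2c(C)cc(OCc3ccccc3)c(OCc3ccccc3)c2O1 | intermediate
13 | 7,8-bis(benzyloxy)-2,5-dimethyl-2-[(3E,7E)-4,8,12-trimethyltrideca-3,7,11-trien-1-yl]chroman-4-ol (racemic, both diastereomers, as aluminium alkoxide, not isolated) | CC(C)=CCC/C(C)=C/CC/C(C)=C/CCC1(C)CC(O)c2c(C)cc(OCc3ccccc3)c(OCc3ccccc3)c2O1 | intermediate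
14 | racemic 7,8-bis(benzyloxy)-2,5-dimethyl-2-[(3E,7E)-4,8,12-trimethyltrideca-3,7,11-trien-1-yl]chromane | CC(C)=CCC/C(C)=C/CC/C(C)=C/CCC1(C)CCc2c(C)cc(OCc3ccccc3)c(OCc3ccccc3)c2O1 | intermediate
15 | (2S)-7,8-bis(benzyloxy)-2,5-dimethyl-2-[(3E,7E)-4,8,12-trimethyltrideca-3,7,11-trien-1-yl]chromane | CC(C)=CCC/C(C)=C/CC/C(C)=C/CC[C@@]1(C)CCc2c(C)cc(OCc3ccccc3)c(OCc3ccccc3)c2O1 | intermediate
16 | (2S)-2,5-dimethyl-2-[(3E,7E)-4,8,12-trimethyltrideca-3,7,11-trien-1-yl]chromane-7,8-diol | CC(C)=CCC/C(C)=C/CC/C(C)=C/CC[C@@]1(C)CCc2c(C)cc(O)c(O)c2O1 | target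

**Step count and risks**
Total steps: 10 (two three-step branches, then four common steps).
Longest linear sequence: 7 steps (7 → 8 → 9 → 10 → 12 → 14 → 15 → 16; the branch from 1 is equally long).

Most likely to fail, step 7 (Kabbe condensation): the acetyl group is flanked by OH and CH3, and 6 can self-condense, so conversion or ring closure may be poor. The fallback sets out from 10 (with 6) and comes back at 12. Compound 10 is converted with LDA (2.2 equiv, THF, −78 °C) into its phenoxide/enolate dianion, which adds to 6 in a directed aldol addition to give the adduct racemic (6E,10E)-1-[3,4-bis(benzyloxy)-2-hydroxy-6-methylphenyl]-3-hydroxy-3,7,11,15-tetramethylhexadeca-6,10,14-trien-1-one F1. Catalytic TsOH·H2O in toluene at 60 °C then dehydrates the tertiary aldol to enone 11, which cyclises by oxa-Michael addition to 12.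

Most likely to fail, step 8 (mixed-hydride deoxygenation): the benzylic cation may lose a proton to give the 2H-chromene, or the Lewis acid may attack a benzyl ether. The fallback sets out from 12 and comes back at 14 without any cation or Lewis acid. Compound 12 is condensed with tosylhydrazide (EtOH, cat. AcOH, reflux) to the tosylhydrazone racemic N′-{7,8-bis(benzyloxy)-2,5-dimethyl-2-[(3E,7E)-4,8,12-trimethyltrideca-3,7,11-trien-1-yl]chroman-4-ylidene}-4-methylbenzenesulfonohydrazide F2. Catecholborane (CHCl3, 0 °C → rt) followed by NaOAc·3H2O at reflux (Caglioti/Kabalka reduction) expels sulfinate and N2 and leaves the CH2 of 14; the isolated alkenes are not hydroborated at this temperature.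

Most likely to fail, step 9 (chromatographic resolution): baseline separation, throughput or the configurational assignment may be unsatisfactory. The fallback sets out from 12 and comes back at 15, replacing physical resolution by a catalyst-controlled reduction. Noyori asymmetric transfer hydrogenation of racemic 12 with RuCl[(S,S)-TsDPEN](p-cymene) in HCO2H/Et3N (5:2) at 30 °C sets C-4 as (S) in both antipodes. This gives two diastereomers, (2S,4S)-7,8-bis(benzyloxy)-2,5-dimethyl-2-[(3E,7E)-4,8,12-trimethyltrideca-3,7,11-trien-1-yl]chroman-4-ol F3 and (2R,4S)-7,8-bis(benzyloxy)-2,5-dimethyl-2-[(3E,7E)-4,8,12-trimethyltrideca-3,7,11-trien-1-yl]chroman-4-ol F4, which are separated on silica or by achiral HPLC. NOE contacts of 4-H give the relative configuration and hence the absolute configuration at C-2. F3 is then hydrogenolysed at C-4 with LiAlH4/AlCl3 as in step 8 to give 15.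

**Further compounds**
F1 | step 7 | racemic (6E,10E)-1-[3,4-bis(benzyloxy)-2-hydroxy-6-methylphenyl]-3-hydroxy-3,7,11,15-tetramethylhexadeca-6,10,14-trien-1-one | CC(C)=CCC/C(C)=C/CC/C(C)=C/CCC(C)(O)CC(=O)c1c(C)cc(OCc2ccccc2)c(OCc2ccccc2)c1O
F2 | step 8 | racemic N′-{7,8-bis(benzyloxy)-2,5-dimethyl-2-[(3E,7E)-4,8,12-trimethyltrideca-3,7,11-trien-1-yl]chroman-4-ylidene}-4-methylbenzenesulfonohydrazide | CC(C)=CCC/C(C)=C/CC/C(C)=C/CCC1(C)CC(=NNS(=O)(=O)c4ccc(C)cc4)c2c(C)cc(OCc3ccccc3)c(OCc3ccccc3)c2O1
F3 | step 9 | (2S,4S)-7,8-bis(benzyloxy)-2,5-dimethyl-2-[(3E,7E)-4,8,12-trimethyltrideca-3,7,11-trien-1-yl]chroman-4-ol | CC(C)=CCC/C(C)=C/CC/C(C)=C/CC[C@@]1(C)C[C@H](O)c2c(C)cc(OCc3ccccc3)c(OCc3ccccc3)c2O1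
F4 | step 9 | (2R,4S)-7,8-bis(benzyloxy)-2,5-dimethyl-2-[(3E,7E)-4,8,12-trimethyltrideca-3,7,11-trien-1-yl]chroman-4-ol | CC(C)=CCC/C(C)=C/CC/C(C)=C/CC[C@]1(C)C[C@H](O)c2c(C)cc(OCc3ccccc3)c(OCc3ccccc3)c2O1
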